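**Retrosynthetic overview**
1. The last bond made is the C14–O ester. The carboxylate of the butenolide acid opens the spiro-oxirane CH2 of the second monomer, as the fungal dimers are thought to arise. Acid then removes the tert-butyl esters.
2. The butenolide comes from anti elimination of the 10-epi-oxirane (H1 and C10–O antiperiplanar) to the C1=C10 allylic alcohol, followed by lactonisation on C2. The natural 10S-oxirane resists this elimination and serves as the electrophile, so both epoxide epimers of one alkene are used.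
3. The cyclohexane is closed at C1–C6. A C1=C10(CH3) dienolate π-system attacks a C4–C5–C6 π-allyl cation equivalent (palladium, from a vinyl oxirane) and ends as the exocyclic C10=C14 alkene. This is the cadinyl closure with γ-cadinene-type termination, in seco form.
4. The acyclic precursor comes from isovaleraldehyde and methyl vinyl ketone (C7 set by enamine catalysis), an oxalyl ylide (C4, C5, C15), CH2 transfer (C3) and a phosphonoacetate (C1, C2).
5. Rings form in this order: sacrificial C3–C4 oxirane, carbocycle, spiro-oxirane, butenolide.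

Assumption: cadinane (heptelidic acid) locants are used (ring C1, C6–C10; C2 = carboxyl on C1; chain C5=C4(C3H2O)(C15O2) on C6; isopropyl on C7; C14 on C10). The presumed biosynthesis is taken as farnesyl → closure of C1=C10 onto the C4–C6 allyl cation → seco-cadinane 10(14)-epoxide → butenolide by epoxide elimination and lactonisation, and dimer by carboxylate–epoxide opening.

**Step 1**
Reactants: 1 methyltriphenylphosphonium bromide; 2 di-tert-butyl oxalate
Product: 4 tert-butyl 2-oxo-3-(triphenyl-λ5-phosphanylidene)propanoate, via methylidenetriphenylphosphorane 3 (not isolated)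
Conditions: KOtBu (1.1 equiv), THF, 0 °C; then 2, −78 °C → rt
Reagents that add atoms: none
Why: Acylation of a non-stabilised Wittig ylide by an activated oxalate ester, in which the released tert-butoxide deprotonates the acylphosphonium salt and the stabilised ylide plus the bulky remaining ester stop a second acylation; no stereocentre is formed.

**Step 2**
Reactants: 5 3-methylbutanal; 6 but-3-en-2-one
Product: 7 (2R)-5-oxo-2-(propan-2-yl)hexanal
Conditions: (R)-2-[methoxy(diphenyl)methyl]pyrrolidine (5 mol %), ethyl 3,4-dihydroxybenzoate (20 mol %), neat, 4 °C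
Reagents that add atoms: none
Why: Enamine-catalysed asymmetric Michael addition, in which the CPh2OMe group shields one face of the E-enamine of 5 so that the enone adds to the open face and sets C7 as R (about 90 % ee or better expected for this catalyst class).

**Step 3**
Reactants: 7 (2R)-5-oxo-2-(propan-2-yl)hexanal; 4 tert-butyl 2-oxo-3-(triphenyl-λ5-phosphanylidene)propanoate
Product: 8 tert-butyl (3E,5R)-2,8-dioxo-5-(propan-2-yl)non-3-enoate
Conditions: toluene, 70 °C
Reagents that add atoms: none
Why: Wittig olefination with a stabilised acyl ylide, which is E-selective, attacks the aldehyde but not the methyl ketone, and is neutral enough to leave the α-stereocentre C7 intact.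

**Step 4**
Reactants: 8 tert-butyl (3E,5R)-2,8-dioxo-5-(propan-2-yl)non-3-enoate
Product: 9 tert-butyl 2-[(1E,3R)-6-oxo-3-(propan-2-yl)hept-1-en-1-yl]oxirane-2-carboxylate (both epimers at oxirane C2 = C4)
Conditions: Me3SI, KHMDS (1.0 equiv each), THF, −20 °C; added to 8 at −78 → −30 °C
Reagents that add atoms: trimethylsulfonium iodide, C[S+](C)C.[I-]
Why: Johnson–Corey–Chaykovsky epoxidation, in which the unstabilised sulfonium methylide adds irreversibly in 1,2 fashion to the far more electrophilic α-keto ester carbonyl (not the methyl ketone, not C6); the new C4 centre forms unselectively and does not matter because it becomes sp2 in step 6.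

**Step 5**
Reactants: 9 tert-butyl 2-[(1E,3R)-6-oxo-3-(propan-2-yl)hept-1-en-1-yl]oxirane-2-carboxylate; 10 tert-butyl diethylphosphonoacetate
Product: 12 tert-butyl 2-[(1E,3R,6E)-8-tert-butoxy-6-methyl-8-oxo-3-(propan-2-yl)octa-1,6-dien-1-yl]oxirane-2-carboxylate, via sodium phosphonoacetate carbanion 11 (not isolated)
Conditions: NaH, THF, 0 °C; then 9, rt → 45 °C; E isomer (about 5:1) isolated by chromatography
Reagents that add atoms: none
Why: Horner–Wadsworth–Emmons olefination of the methyl ketone, in which the soft carbanion leaves the oxirane and the hindered esters alone, and the major E isomer places the C14 methyl cis to the ester, the position that LDA deprotonates in step 6.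

**Step 6 (key step)**
Reactants: 12 tert-butyl 2-[(1E,3R,6E)-8-tert-butoxy-6-methyl-8-oxo-3-(propan-2-yl)octa-1,6-dien-1-yl]oxirane-2-carboxylate
Product: 15 tert-butyl (1S,2S,3R)-2-[(1E)-3-tert-butoxy-2-(hydroxymethyl)-3-oxoprop-1-en-1-yl]-6-methylidene-3-(propan-2-yl)cyclohexane-1-carboxylate, via silyl ketene acetal 13 (not isolated), via cyclised trimethylsilyl ether 14 (not isolated)
Conditions: LDA, DMPU, TMSCl, THF, −78 °C; evaporate, pentane, filter; Pd2(dba)3·CHCl3 (5 mol %), dppe (12 mol %), THF (0.01 M), 45 °C; 10 % aq citric acid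
Reagents that add atoms: none
Why: Proposed new method: zerovalent palladium ionises either C4 epimer of the vinyl oxirane to a C4–C5–C6 π-allyl cation whose alkoxide strips the silyl group from the ketene acetal, and the freed dienolate attacks C6 through its α-carbon C1 (six-membered chair, whereas attack through C14 or at quaternary C4 would need eight-membered rings), leaving the exocyclic C10=C14 alkene with isopropyl, alkenyl and ester groups all equatorial (6S and 1S set from 7R), while the π-allyl faces and termini equilibrate through the O-bound palladium dienolate so that the ester ends syn (C6 trans to C15, 4E); the closest known reaction types are the Tsuji–Trost alkylation with vinyl epoxides under neutral conditions, the palladium-catalysed allylation of ketene silyl acetals with allyl carbonates, and the deconjugative α-alkylation of senecioate-type dienolates.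

**Step 7**
Reactants: 15 tert-butyl (1S,2S,3R)-2-[(1E)-3-tert-butoxy-2-(hydroxymethyl)-3-oxoprop-1-en-1-yl]-6-methylidene-3-(propan-2-yl)cyclohexane-1-carboxylate
Product: 16 tert-butyl (3S,4S,5S,6R)-5-[(1E)-3-tert-butoxy-2-(hydroxymethyl)-3-oxoprop-1-en-1-yl]-6-(propan-2-yl)-1-oxaspiro[2.5]octane-4-carboxylate (10S, O equatorial); 17 its (3R,4S,5S,6R) epimer (10R, O axial), both isolated by chromatography
Conditions: mCPBA (1.1 equiv), NaHCO3, CH2Cl2, 0 °C
Reagents that add atoms: mCPBA (3-chloroperoxybenzoic acid), OOC(=O)c1cccc(Cl)c1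
Why: Prilezhaev epoxidation, in which only the electron-rich 1,1-disubstituted C10=C14 alkene reacts (the enoate is inert), equatorial attack gives 10S (16) and axial attack gives 10R (17) in comparable amounts (axial slightly favoured, as for methylenecyclohexanes), and both are used because each half of the target needs one epimer.

**Step 8**
Reactants: 17 (10R)-spiro-oxirane diester
Product: 19 (2E)-2-(hydroxymethyl)-3-[(4S,5R)-3-oxo-5-(propan-2-yl)-1,3,4,5,6,7-hexahydro-2-benzofuran-4-yl]prop-2-enoic acid, via allylic alcohol diester 18 (not isolated)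
Conditions: DBU (2 equiv), CH2Cl2, rt → 40 °C; then TFA (excess), 0 °C → rt; aq NaHCO3, then pH 3
Reagents that add atoms: none
Why: Base-induced isomerisation of a β,γ-epoxy ester to the γ-hydroxy enoate (E2/E1cB) followed by acidolysis and lactonisation, in which the axial C10–O bond of 17 is antiperiplanar to axial H1, the resulting C14 hydroxyl sits cis to C2 on the C1=C10 alkene and closes the butenolide once TFA removes the tert-butyl groups, and C6 and C7 are untouched.

**Step 9**
Reactants: 16 (10S)-spiro-oxirane diester; 19 butenolide acid (1.3 equiv)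
Product: 21 di-tert-butyl ester (at C2 and C15 of the cyclohexanol half) of the target, via cesium carboxylate 20 (not isolated)
Conditions: Cs2CO3 (0.3 equiv), DMF (0.5 M), 65 °C; pH 4 work-up, excess 19 recovered
Reagents that add atoms: none
Why: Base-catalysed addition of a carboxylic acid to an epoxide (SN2 at the oxirane CH2), which leaves C10 untouched (10S retained); the free hydroxyls do not compete, the excess acid protonates the tertiary alkoxide at once (no retro-aldol, no acyl shift), and the equatorial C10–O bond of 16 is gauche to axial H1, so elimination is slow.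

**Step 10**
Reactants: 21 di-tert-butyl ester of the target
Product: 22 CNP0071646.2, (1S,2S,3R,6S)-2-[(1E)-2-carboxy-3-hydroxyprop-1-en-1-yl]-6-hydroxy-6-({[(2E)-2-(hydroxymethyl)-3-[(4S,5R)-3-oxo-5-(propan-2-yl)-1,3,4,5,6,7-hexahydro-2-benzofuran-4-yl]prop-2-enoyl]oxy}methyl)-3-(propan-2-yl)cyclohexane-1-carboxylic acid
Conditions: TFA/CH2Cl2 1:3, 0 °C → rt; evaporate; brief aq NaHCO3/MeOH, then pH 3
Reagents that add atoms: none
Why: Acidolysis of tert-butyl esters (alkyl–oxygen cleavage), which spares the inter-unit enoate ester, the butenolide and the tertiary alcohol (ionisation at C10 is disfavoured by the flanking acyloxymethyl and carboxyl-bearing carbons), so no stereocentre is touched.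

**Compound list**
1 | methyltriphenylphosphonium bromide | C[P+](c1ccccc1)(c1ccccc1)c1ccccc1.[Br-] | starting material
2 | di-tert-butyl oxalate | CC(C)(C)OC(=O)C(=O)OC(C)(C)C | starting material
3 | methylidenetriphenylphosphorane | C=P(c1ccccc1)(c1ccccc1)c1ccccc1 | intermediate
4 | tert-butyl 2-oxo-3-(triphenyl-λ5-phosphanylidene)propanoate | CC(C)(C)OC(=O)C(=O)C=P(c1ccccc1)(c1ccccc1)c1ccccc1 | intermediate
5 | 3-methylbutanal | CC(C)CC=O | starting material
6 | but-3-en-2-one | CC(=O)C=C | starting material
7 | (2R)-5-oxo-2-(propan-2-yl)hexanal | CC(C)[C@@H](CCC(C)=O)C=O | intermediate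
8 | tert-butyl (3E,5R)-2,8-dioxo-5-(propan-2-yl)non-3-enoate | CC(C)[C@@H](CCC(C)=O)/C=C/C(=O)C(=O)OC(C)(C)C | intermediate
9 | tert-butyl 2-[(1E,3R)-6-oxo-3-(propan-2-yl)hept-1-en-1-yl]oxirane-2-carboxylate (both oxirane epimers) | CC(C)[C@@H](CCC(C)=O)/C=C/C1(CO1)C(=O)OC(C)(C)C | intermediate
10 | tert-butyl diethylphosphonoacetate | CCOP(=O)(CC(=O)OC(C)(C)C)OCC | starting material
11 | sodium salt of the carbanion of 10 | CCOP(=O)(OCC)[CH-]C(=O)OC(C)(C)C.[Na+] | intermediate
12 | tert-butyl 2-[(1E,3R,6E)-8-tert-butoxy-6-methyl-8-oxo-3-(propan-2-yl)octa-1,6-dien-1-yl]oxirane-2-carboxylate (both oxirane epimers) | CC(C)[C@@H](CC/C(C)=C/C(=O)OC(C)(C)C)/C=C/C1(CO1)C(=O)OC(C)(C)C | intermediate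
13 | O-trimethylsilyl O-tert-butyl ketene acetal of 12 (C14H2=C10–C1H=C2 dienolate silyl ether) | CC(C)[C@@H](CCC(=C)C=C(OC(C)(C)C)O[Si](C)(C)C)/C=C/C1(CO1)C(=O)OC(C)(C)C | intermediate
14 | C3-O-trimethylsilyl ether of 15 | CC(C)[C@H]1CCC(=C)[C@@H](C(=O)OC(C)(C)C)[C@@H]1/C=C(\CO[Si](C)(C)C)C(=O)OC(C)(C)C | intermediate
15 | tert-butyl (1S,2S,3R)-2-[(1E)-3-tert-butoxy-2-(hydroxymethyl)-3-oxoprop-1-en-1-yl]-6-methylidene-3-(propan-2-yl)cyclohexane-1-carboxylate | CC(C)[C@H]1CCC(=C)[C@@H](C(=O)OC(C)(C)C)[C@@H]1/C=C(\CO)C(=O)OC(C)(C)C | intermediate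
16 | (3S,4S,5S,6R)-1-oxaspiro[2.5]octane diester (10S, natural series) | CC(C)[C@H]1CC[C@@]2(CO2)[C@@H](C(=O)OC(C)(C)C)[C@@H]1/C=C(\CO)C(=O)OC(C)(C)C | intermediate
17 | (3R,4S,5S,6R)-1-oxaspiro[2.5]octane diester (10R epimer) | CC(C)[C@H]1CC[C@]2(CO2)[C@@H](C(=O)OC(C)(C)C)[C@@H]1/C=C(\CO)C(=O)OC(C)(C)C | intermediate
18 | tert-butyl (5R,6S)-6-[(1E)-3-tert-butoxy-2-(hydroxymethyl)-3-oxoprop-1-en-1-yl]-2-(hydroxymethyl)-5-(propan-2-yl)cyclohex-1-ene-1-carboxylate | CC(C)[C@H]1CCC(CO)=C(C(=O)OC(C)(C)C)[C@@H]1/C=C(\CO)C(=O)OC(C)(C)C | intermediate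
19 | (2E)-2-(hydroxymethyl)-3-[(4S,5R)-3-oxo-5-(propan-2-yl)-1,3,4,5,6,7-hexahydro-2-benzofuran-4-yl]prop-2-enoic acid | O=C(O)/C(CO)=C/[C@H]1C2=C(CC[C@@H]1C(C)C)COC2=O | intermediate
20 | cesium salt of 19 | [Cs+].[O-]C(=O)/C(CO)=C/[C@H]1C2=C(CC[C@@H]1C(C)C)COC2=O | intermediate
21 | di-tert-butyl ester of 22 | CC(C)[C@H]1CC[C@@](O)(COC(=O)/C(=C/[C@H]2C3=C(CC[C@@H]2C(C)C)COC3=O)CO)[C@@H](C(=O)OC(C)(C)C)[C@@H]1/C=C(\CO)C(=O)OC(C)(C)C | intermediate
22 | CNP0071646.2 | CC(C)[C@H]1CC[C@@](O)(COC(=O)/C(=C/[C@H]2C3=C(CC[C@@H]2C(C)C)COC3=O)CO)[C@@H](C(=O)O)[C@@H]1/C=C(\CO)C(=O)O | target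

**Totals:** 10 steps in all. The longest linear sequence is 9 steps (steps 2–10); step 1 is a side branch.

**The three steps most likely to fail**

Step 6 is the riskiest. The silyl dienolate is a harder nucleophile than those usually used with π-allylpalladium species. The π-allyl intermediate could instead lose H7 to give a diene, or be captured by its own alkoxide. The C1 configuration also rests on a chair model. The fallback replaces the dienolate by a soft β-keto ester and installs C14 afterwards. It sets out from 9 and comes back at 15, one step longer. The kinetic enolate of 9 (LDA, −78 °C) is C-acylated with Boc2O to the β-keto ester F1. Under neutral Tsuji–Trost conditions (Pd2(dba)3·CHCl3, dppe, THF) this closes the same C1–C6 bond to the 10-oxocyclohexane diester F2, in which C1 equilibrates to the equatorial epimer. Non-basic methylenation (Zn, CH2Br2, TiCl4, CH2Cl2, 0 °C) then gives 15.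

Step 9 is next. An enoate carboxylate is a weak nucleophile, the oxirane CH2 is neopentyl-like, and slow elimination of 16 may compete at 65 °C. The fallback acylates a diol instead of opening an epoxide. It sets out from 15 and 19 and comes back at 22.
- OsO4 (cat.) with NMO dihydroxylates only C10=C14 of 15, from the equatorial face as expected for this bulky reagent, to the 10S triol F3.
- Compound 19 is silylated (Et3SiCl, imidazole) to the bis(triethylsilyl) derivative F4. Its silyl ester hydrolyses on aqueous K2CO3 work-up to the O-triethylsilyl acid F5.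
- 1-Chloro-N,N,2-trimethylprop-1-en-1-amine converts F5 to the acid chloride F6.
- 2-Aminoethyl diphenylborinate (10 mol %) with iPr2NEt in MeCN directs acylation to the primary oxygen of the 1,2-diol of F3, because its borinate is far more nucleophilic than the isolated C3 hydroxyl. This gives the triethylsilyl ether F7.
- The conditions of step 10 then remove the silyl and tert-butyl groups to give 22.

Step 4 is the third. The basic ylide may deprotonate the vinylogous C7–H of 8 (racemisation), add in conjugate fashion, or touch the methyl ketone. The fallback makes the oxirane by nucleophilic epoxidation of a diene ester instead of by methylene transfer to a keto ester. It sets out from 7 and comes back at 9, and makes steps 1 and 3 unnecessary. An Arbuzov reaction of commercial tert-butyl 2-(bromomethyl)acrylate with P(OEt)3 gives the allyl phosphonate F8. Treatment with LiHMDS at −78 °C and then 7 gives the cross-conjugated diene ester F9. tBuOOLi (THF, −20 °C, Weitz–Scheffer type) attacks only the acrylate CH2=C unit, because C5=C6 is not in Michael conjugation with the ester. This gives 9.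

**Further compounds**
F1 | step 6 | tert-butyl 2-[(1E,3R)-8-tert-butoxy-6,8-dioxo-3-(propan-2-yl)oct-1-en-1-yl]oxirane-2-carboxylate (both oxirane epimers) | CC(C)[C@@H](CCC(=O)CC(=O)OC(C)(C)C)/C=C/C1(CO1)C(=O)OC(C)(C)C
F2 | step 6 | tert-butyl (1S,2S,3R)-2-[(1E)-3-tert-butoxy-2-(hydroxymethyl)-3-oxoprop-1-en-1-yl]-6-oxo-3-(propan-2-yl)cyclohexane-1-carboxylate | CC(C)[C@H]1CCC(=O)[C@@H](C(=O)OC(C)(C)C)[C@@H]1/C=C(\CO)C(=O)OC(C)(C)C
F3 | step 9 | tert-butyl (1S,2S,3R,6S)-2-[(1E)-3-tert-butoxy-2-(hydroxymethyl)-3-oxoprop-1-en-1-yl]-6-hydroxy-6-(hydroxymethyl)-3-(propan-2-yl)cyclohexane-1-carboxylate | CC(C)[C@H]1CC[C@@](O)(CO)[C@@H](C(=O)OC(C)(C)C)[C@@H]1/C=C(\CO)C(=O)OC(C)(C)C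
F4 | step 9 | triethylsilyl ester of the O-triethylsilyl ether of 19 | CC[Si](CC)(CC)OC(=O)/C(CO[Si](CC)(CC)CC)=C/[C@H]1C2=C(CC[C@@H]1C(C)C)COC2=O
F5 | step 9 | O-triethylsilyl ether of 19 (free acid) | O=C(O)/C(CO[Si](CC)(CC)CC)=C/[C@H]1C2=C(CC[C@@H]1C(C)C)COC2=O
F6 | step 9 | acid chloride of F5 | O=C(Cl)/C(CO[Si](CC)(CC)CC)=C/[C@H]1C2=C(CC[C@@H]1C(C)C)COC2=O
F7 | step 9 | O-triethylsilyl ether (butenolide half) of 21 | CC(C)[C@H]1CC[C@@](O)(COC(=O)/C(=C/[C@H]2C3=C(CC[C@@H]2C(C)C)COC3=O)CO[Si](CC)(CC)CC)[C@@H](C(=O)OC(C)(C)C)[C@@H]1/C=C(\CO)C(=O)OC(C)(C)C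
F8 | step 4 | tert-butyl 2-[(diethoxyphosphoryl)methyl]prop-2-enoate | CCOP(=O)(CC(=C)C(=O)OC(C)(C)C)OCC
F9 | step 4 | tert-butyl (3E,5R)-2-methylidene-8-oxo-5-(propan-2-yl)non-3-enoate | CC(C)[C@@H](CCC(C)=O)/C=C/C(=C)C(=O)OC(C)(C)C
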